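**Retrosynthetic overview**
1. Target 21 ⇐ 20 (HF desilylation) ⇐ 19 (ring C closed last by SNAr of O8 on the ortho-fluoroaroyl group) ⇐ 17 (silane opening of the O8–C-beta ketal bond).
2. Feature: in the target O8, C8, C-alpha and C-beta are contiguous and C-beta is tied back to C7 through O7. The C8(O8)–C-alpha–C-beta(O7) array of rings A and F is therefore the opened form of an oxetane inside a 2,5-dioxabicyclo[2.1.1]hexane whose two-atom bridge is C7–O7.
3. 17 ⇐ 16: intramolecular crossed Paternò–Büchi addition of the C8 quinone carbonyl to the 7-O-enol ether, forming C8–C-alpha and O8–C-beta (ring F plus the oxetane).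
4. 16 ⇐ 15 ⇐ 14 ⇐ 8 + 13: O7–C-beta bond by benzylic epoxide opening, oxidation to the 1,2-dione, enol silylation; O7 can then sit only on the anisyl carbon.
5. 8 ⇐ 7 ⇐ 1 + 3 (aldol, hydrogenation, asymmetric transfer hydrogenation, Mitsunobu, Teuber oxidation); 13 ⇐ 9 + 11. Ring order: B, A (as quinone), F with the oxetane, C.

Key step: step 13

**Remarks and assumptions**
- Labels: flavan numbering (O1, C2–C8a) is kept throughout; O7 and O8 are the oxygens on C7 and C8. C-alpha is the carbinol carbon of the target (it bears OH and the ring-C carbonyl); C-beta is the CH(4-methoxyphenyl) carbon. Ring A = carbocycle C4a–C8a; ring B = pyran (O1, C2, C3, C4); ring F = C8, C-alpha, C-beta, O7, C7; ring C = O8, C8, C-alpha, C=O and two aryl carbons. An = 4-methoxyphenyl; ArF = 2-fluoro-4,6-dimethoxyphenyl.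
- The target SMILES is read as C2 R, C8 S, C-alpha R, C-beta S. On ring F, O8 and the ring-C carbonyl are cis, and An on C-beta is trans to them (cis to OH).
- Regiochemistry of the enol ether: it is built through the C-beta–O7 bond on an epoxide. O-arylation of an unsymmetrical 2-silyloxy-1,3-dione enolate by a 7-alkoxyquinone would leave both enolate oxygens free to attack.
- 14 and 15 are carried as mixtures at the side-chain sp3 centres, which become sp2 in step 12. 16 may form as an E/Z mixture; the Z isomer is drawn, and both isomers should converge because the key step passes through a freely rotating C-alpha radical.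
- Assumption: acylation of 9 occurs mainly ortho to F and para to OMe; the minor 4-fluoro-2,6-dimethoxy isomer is removed.

**Route**

Step 1
Reactants: 1 2,4,6-trihydroxybenzaldehyde
Product: 2 2,4,6-tris(benzyloxy)benzaldehyde
Conditions: BnBr (3.5 equiv), K2CO3, DMF, 60 °C
Reagents that add atoms: benzyl bromide, BrCc1ccccc1
Why: Williamson O-benzylation of all three phenols keeps the aldehyde electrophilic for the aldol step and lets one hydrogenation remove the groups later.

Step 2
Reactants: 2 2,4,6-tris(benzyloxy)benzaldehyde; 3 4'-methoxyacetophenone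
Product: 4 (E)-1-(4-methoxyphenyl)-3-[2,4,6-tris(benzyloxy)phenyl]prop-2-en-1-one
Conditions: KOH, EtOH/THF, rt
Reagents that add atoms: none
Why: Claisen–Schmidt aldol condensation of the methyl ketone enolate with the non-enolisable aldehyde, dehydration giving the (E)-enone.

Step 3
Reactants: 4 (E)-1-(4-methoxyphenyl)-3-[2,4,6-tris(benzyloxy)phenyl]prop-2-en-1-one
Product: 5 1-(4-methoxyphenyl)-3-(2,4,6-trihydroxyphenyl)propan-1-one
Conditions: H2 (1 atm), Pd/C, EtOAc/MeOH, rt
Reagents that add atoms: none
Why: Heterogeneous hydrogenation saturates the enone C=C and hydrogenolyses the three benzyl ethers in one operation, the electron-rich aryl ketone being reduced much more slowly.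

Step 4
Reactants: 5 1-(4-methoxyphenyl)-3-(2,4,6-trihydroxyphenyl)propan-1-one
Product: 6 2-[(3S)-3-hydroxy-3-(4-methoxyphenyl)propyl]benzene-1,3,5-triol
Conditions: RuCl[(S,S)-TsDPEN](p-cymene) (1 mol %), HCO2Na, MeOH/H2O, 40 °C
Reagents that add atoms: none
Why: Noyori asymmetric transfer hydrogenation, in which the (S,S)-ligated ruthenium hydride reduces the aryl ketone to the (S)-carbinol (aryl as the directing large group), run in near-neutral formate so that the hydroxy ketone does not ionise through its hemiketal.

Step 5
Reactants: 6 2-[(3S)-3-hydroxy-3-(4-methoxyphenyl)propyl]benzene-1,3,5-triol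
Product: 7 (2R)-2-(4-methoxyphenyl)chromane-5,7-diol
Conditions: PPh3, DIAD, THF, −10 °C → rt
Reagents that add atoms: none
Why: Intramolecular Mitsunobu etherification (6-exo-tet): one of the two equivalent ortho phenols displaces the benzylic oxyphosphonium group with inversion, so the (S)-carbinol gives the (R)-flavan and closes ring B; low temperature limits SN1 leakage at the anisyl carbinol.

Step 6
Reactants: 7 (2R)-2-(4-methoxyphenyl)chromane-5,7-diol
Product: 8 (2R)-7-hydroxy-2-(4-methoxyphenyl)chromane-5,8-dione
Conditions: (KSO3)2NO (2.5 equiv), KH2PO4 buffer, acetone/H2O, 0 °C → rt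
Reagents that add atoms: potassium nitrosodisulfonate, [O]N(S(=O)(=O)[O-])S(=O)(=O)[O-].[K+].[K+]
Why: Teuber oxidation, in which the nitroxyl radical oxidises the phenol at its free para position (C8, para to the C5 hydroxyl) to the para-quinone and leaves the 7-OH as an acidic hydroxyquinone oxygen.

Step 7
Reactants: 9 1-fluoro-3,5-dimethoxybenzene
Product: 10 1-(2-fluoro-4,6-dimethoxyphenyl)ethanone
Conditions: Ac2O, TfOH (10 mol %), CH2Cl2, 0 °C → rt
Reagents that add atoms: acetic anhydride, CC(=O)OC(C)=O
Why: Friedel–Crafts acylation at the position para to one methoxy group and ortho to fluorine, the site between the two methoxy groups being more hindered.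

Step 8
Reactants: 10 1-(2-fluoro-4,6-dimethoxyphenyl)ethanone; 11 4-methoxybenzaldehyde
Product: 12 (E)-1-(2-fluoro-4,6-dimethoxyphenyl)-3-(4-methoxyphenyl)prop-2-en-1-one
Conditions: NaOH (aq), EtOH, rt
Reagents that add atoms: none
Why: Claisen–Schmidt condensation; at room temperature the fluoroarene, activated only by one ortho ketone, should not undergo SNAr with the base.

Step 9
Reactants: 12 (E)-1-(2-fluoro-4,6-dimethoxyphenyl)-3-(4-methoxyphenyl)prop-2-en-1-one
Product: 13 rac-trans-(2-fluoro-4,6-dimethoxyphenyl)[3-(4-methoxyphenyl)oxiran-2-yl]methanone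
Conditions: H2O2 (30 %), NaOH, MeOH/THF, 0 °C
Reagents that add atoms: hydrogen peroxide, OO
Why: Weitz–Scheffer nucleophilic epoxidation gives the trans epoxy ketone; it is used racemic because both of its stereocentres become sp2 in steps 11 and 12.

Step 10
Reactants: 8 (2R)-7-hydroxy-2-(4-methoxyphenyl)chromane-5,8-dione; 13 rac-trans-(2-fluoro-4,6-dimethoxyphenyl)[3-(4-methoxyphenyl)oxiran-2-yl]methanone
Product: 14 (2R)-7-[3-(2-fluoro-4,6-dimethoxyphenyl)-2-hydroxy-1-(4-methoxyphenyl)-3-oxopropoxy]-2-(4-methoxyphenyl)chromane-5,8-dione (diastereomer mixture)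
Conditions: 13 (1.5 equiv), ClCH2CH2Cl, 4 Å MS, 50 °C, dark
Reagents that add atoms: none
Why: Acid-type opening of an aryl epoxide: the hydroxyquinone (a vinylogous carboxylic acid, pKa about 4–5) protonates the epoxide and the ion pair collapses at the anisyl-stabilised benzylic carbon, so O7 is attached to C-beta only; the less hindered O7 is alkylated and the para-quinone is retained.

Step 11
Reactants: 14 (2R)-7-[3-(2-fluoro-4,6-dimethoxyphenyl)-2-hydroxy-1-(4-methoxyphenyl)-3-oxopropoxy]-2-(4-methoxyphenyl)chromane-5,8-dione
Product: 15 (2R)-7-[3-(2-fluoro-4,6-dimethoxyphenyl)-1-(4-methoxyphenyl)-2,3-dioxopropoxy]-2-(4-methoxyphenyl)chromane-5,8-dione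
Conditions: Dess–Martin periodinane, CH2Cl2, 0 °C → rt
Reagents that add atoms: none
Why: Dess–Martin oxidation of the alpha-hydroxy ketone to the 1,2-dione under neutral conditions that the quinone and the benzylic ether tolerate.

Step 12
Reactants: 15 (2R)-7-[3-(2-fluoro-4,6-dimethoxyphenyl)-1-(4-methoxyphenyl)-2,3-dioxopropoxy]-2-(4-methoxyphenyl)chromane-5,8-dione
Product: 16 (2R)-7-{[(Z)-2-(tert-butyldimethylsilyloxy)-3-(2-fluoro-4,6-dimethoxyphenyl)-1-(4-methoxyphenyl)-3-oxoprop-1-en-1-yl]oxy}-2-(4-methoxyphenyl)chromane-5,8-dione (photoprecursor)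
Conditions: TBSOTf, i-Pr2NEt, CH2Cl2, −40 → 0 °C
Reagents that add atoms: tert-butyldimethylsilyl triflate, CC(C)(C)[Si](C)(C)OS(=O)(=O)C(F)(F)F
Why: Soft enolisation and O-silylation: C-beta–H is the only enolisable position of the 1,2-dione, so silylation of the C-alpha oxygen can give only the enol ether with O7 and An on C-beta and the aroyl group on C-alpha.

Step 13
Reactants: 16 photoprecursor (7-O-enol ether of the flavan 5,8-quinone)
Product: 17 photoadduct, a 2,5-dioxabicyclo[2.1.1]hexane (C8 bonded to O8 and C-alpha; bridgehead C-beta bears An, O7 and O8; C-alpha bears OTBS over the C7–O7 bridge and the ArF–C(=O) group exo, cis to O8; ring A is now a C5 dienone; C8 as in 21)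
Conditions: hν (450 nm LEDs), degassed benzene (3 mM), 15 °C
Reagents that add atoms: none
Why: Proposed new method: excitation of the quinone n,π* band at 450 nm (no other chromophore of 16, and not the product dienone, absorbs there) gives the triplet, whose C8 carbonyl oxygen bonds to C-beta, directly or after electron transfer from the enol ether, and the resulting triplet 1,4-biradical (aryloxyl radical with spin at C8, captodative radical at C-alpha) closes the C8–C-alpha bond after intersystem crossing. The closest known reactions are the Paternò–Büchi spiro-oxetane formation of 1,4-benzoquinones with alkenes and the crossed intramolecular [2+2] photocycloaddition of 1,5-dienes to bicyclo[2.1.1]hexanes; new here is a quinone carbonyl joined to the alkene by the two-atom C7–O7 link. The first bond closes the five-membered ring O8–C8–C7–O7–C-beta in a 5-exo-trig mode (rule of five), and radical recombination then closes the oxetane (4-exo) and with it ring F, because the straight adduct would need a bicyclo[2.2.0] skeleton, [2+2] with C6=C7 is geometrically impossible and coupling at C6 would create an sp2 bridgehead. C-beta is fixed as a bridgehead once C8 is set; C-alpha is set in the biradical collapse, where rotation about C-alpha–C-beta erases the enol ether geometry and the bulkier aroyl group is expected to take the exo position pointing away from the C7–O7 bridge (cis to O8) with the OTBS group over the bridge; C8 depends on the quinone face attacked, which the remote C2 centre cannot bias. The step thus needs crossed regioselectivity, secured by the tether length, and should give two C8 diastereomers (about 1:1 expected) that are separated by chromatography, only the one drawn being carried on.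

Step 14
Reactants: 17 photoadduct
Product: 19 ring-F tertiary alcohol (C8–OH; C-alpha with OTBS and ArF–C(=O); C-beta with H and An; all centres as in 21), via C8 triethylsilyl ether 18 (not isolated)
Conditions: Et3SiH (20 equiv), Et3SiOTf (0.5 equiv), 2,6-di-tert-butyl-4-methylpyridine (0.2 equiv), CH2Cl2, −78 °C; then PPTS, MeOH, 0 °C
Reagents that add atoms: none
Why: Lewis acid/silane reductive opening of a ketal (ionic hydrogenation): the silyl triflate silylates the basic oxetane oxygen O8, the strained C-beta–O8 bond ionises to the An- and O7-stabilised oxocarbenium ion with O8 leaving as a neutral silyl ether (which, unlike a borate, should not push a Grob-type cycloreversion back to 16), and Et3SiH in large excess adds hydride from the inside face of the ring-F envelope, cis to the pseudoaxial C8–O8 bond and anti to the pseudoaxial C-alpha–OTBS bond, which sets C-beta with H cis to O8 and An cis to OTBS; mild methanolysis then removes the tertiary triethylsilyl group while the tertiary TBS ether stays.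

Step 15
Reactants: 19 ring-F tertiary alcohol
Product: 20 C-alpha O-TBS ether of the target (rings A, B, C, F complete)
Conditions: KN(SiMe3)2 (1.05 equiv), THF, −78 °C; 18-crown-6, −78 → −20 °C
Reagents that add atoms: none
Why: Intramolecular SNAr (addition–elimination through a Meisenheimer complex) of the C8 alkoxide on the fluoroarene activated by the ortho ketone closes the six-membered chromanone ring C, which is possible because O8 and the aroyl group are cis on ring F; the alkoxide is formed at −78 °C so that cyclisation (negative activation entropy) can compete with retro-aldol cleavage of the C8–C-alpha bond on gentle warming.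

Step 16
Reactants: 20 C-alpha O-TBS ether of the target
Product: 21 target CNP0251458.1
Conditions: HF·pyridine, pyridine, THF, 0 °C → rt
Reagents that add atoms: none
Why: Fluoride-mediated cleavage of the tertiary silyl ether under buffered conditions that leave the benzylic ethers at C2 and C-beta and all four stereocentres untouched.

**Compound list**
1 | 2,4,6-trihydroxybenzaldehyde | O=Cc1c(O)cc(O)cc1O | starting material
2 | 2,4,6-tris(benzyloxy)benzaldehyde | O=Cc1c(OCc2ccccc2)cc(OCc2ccccc2)cc1OCc1ccccc1 | intermediate
3 | 4'-methoxyacetophenone | CC(=O)c1ccc(OC)cc1 | starting material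
4 | (E)-1-(4-methoxyphenyl)-3-[2,4,6-tris(benzyloxy)phenyl]prop-2-en-1-one | COc1ccc(cc1)C(=O)/C=C/c1c(OCc2ccccc2)cc(OCc2ccccc2)cc1OCc1ccccc1 | intermediate
5 | 1-(4-methoxyphenyl)-3-(2,4,6-trihydroxyphenyl)propan-1-one | COc1ccc(cc1)C(=O)CCc1c(O)cc(O)cc1O | intermediate
6 | 2-[(3S)-3-hydroxy-3-(4-methoxyphenyl)propyl]benzene-1,3,5-triol | COc1ccc(cc1)[C@@H](O)CCc1c(O)cc(O)cc1O | intermediate
7 | (2R)-2-(4-methoxyphenyl)chromane-5,7-diol | COc1ccc(cc1)[C@H]1CCc2c(O)cc(O)cc2O1 | intermediate
8 | (2R)-7-hydroxy-2-(4-methoxyphenyl)chromane-5,8-dione | COc1ccc(cc1)[C@H]1CCC2=C(O1)C(=O)C(O)=CC2=O | intermediate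
9 | 1-fluoro-3,5-dimethoxybenzene | COc1cc(F)cc(OC)c1 | starting material
10 | 1-(2-fluoro-4,6-dimethoxyphenyl)ethanone | CC(=O)c1c(F)cc(OC)cc1OC | intermediate
11 | 4-methoxybenzaldehyde | COc1ccc(C=O)cc1 | starting material
12 | (E)-1-(2-fluoro-4,6-dimethoxyphenyl)-3-(4-methoxyphenyl)prop-2-en-1-one | COc1ccc(cc1)/C=C/C(=O)c1c(F)cc(OC)cc1OC | intermediate
13 | rac-trans-(2-fluoro-4,6-dimethoxyphenyl)[3-(4-methoxyphenyl)oxiran-2-yl]methanone (one enantiomer drawn) | COc1ccc(cc1)[C@H]1O[C@@H]1C(=O)c1c(F)cc(OC)cc1OC | intermediate
14 | (2R)-7-[3-(2-fluoro-4,6-dimethoxyphenyl)-2-hydroxy-1-(4-methoxyphenyl)-3-oxopropoxy]-2-(4-methoxyphenyl)chromane-5,8-dione, side-chain centres mixed | COc1ccc(cc1)[C@H]1CCC2=C(O1)C(=O)C(OC(c3ccc(OC)cc3)C(O)C(=O)c3c(F)cc(OC)cc3OC)=CC2=O | intermediate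
15 | (2R)-7-[3-(2-fluoro-4,6-dimethoxyphenyl)-1-(4-methoxyphenyl)-2,3-dioxopropoxy]-2-(4-methoxyphenyl)chromane-5,8-dione, C-beta mixed | COc1ccc(cc1)[C@H]1CCC2=C(O1)C(=O)C(OC(c3ccc(OC)cc3)C(=O)C(=O)c3c(F)cc(OC)cc3OC)=CC2=O | intermediate
16 | photoprecursor: (R)-flavan 5,8-quinone 7-O-[(Z)-1-An-2-(TBS-oxy)-3-ArF-3-oxoprop-1-enyl] ether | COc1ccc([C@H]2CCC3=C(O2)C(=O)C(O/C(c2ccc(OC)cc2)=C(\O[Si](C)(C)C(C)(C)C)C(=O)c2c(F)cc(OC)cc2OC)=CC3=O)cc1 | intermediate
17 | photoadduct: 2,5-dioxabicyclo[2.1.1]hexane fused to the flavan dienone (aroyl exo, OTBS over the C7–O7 bridge) | COc1ccc([C@H]2CCC3=C(O2)[C@]24O[C@@](c5ccc(OC)cc5)(OC4=CC3=O)[C@]2(O[Si](C)(C)C(C)(C)C)C(=O)c2c(F)cc(OC)cc2OC)cc1 | intermediate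
18 | C8 triethylsilyl ether of 19 | COc1ccc([C@H]2CCC3=C(O2)[C@]2(O[Si](CC)(CC)CC)[C@@](O[Si](C)(C)C(C)(C)C)(C(=O)c4c(F)cc(OC)cc4OC)[C@H](c4ccc(OC)cc4)OC2=CC3=O)cc1 | intermediate
19 | ring-F tertiary alcohol (C8–OH, C-alpha OTBS/aroyl, C-beta H/An) | COc1ccc([C@H]2CCC3=C(O2)[C@]2(O)[C@@](O[Si](C)(C)C(C)(C)C)(C(=O)c4c(F)cc(OC)cc4OC)[C@H](c4ccc(OC)cc4)OC2=CC3=O)cc1 | intermediate
20 | C-alpha O-TBS ether of the target | COc1ccc([C@H]2CCC3=C(O2)[C@]24Oc5cc(OC)cc(OC)c5C(=O)[C@@]2(O[Si](C)(C)C(C)(C)C)[C@H](c2ccc(OC)cc2)OC4=CC3=O)cc1 | intermediate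
21 | CNP0251458.1 | COc1ccc([C@H]2CCC3=C(O2)[C@]24Oc5cc(OC)cc(OC)c5C(=O)[C@@]2(O)[C@H](c2ccc(OC)cc2)OC4=CC3=O)cc1 | target

**Step count**
Total: 16 steps. Longest linear sequence: 13 steps (1 → 21 through steps 1–6 and 10–16); the epoxide arm (steps 7–9) is 3 steps.

**Steps most likely to fail**

1. Step 13 (proposed new method). The excited quinone may decay unproductively by back electron transfer or by reversal of the first C–O bond. The biradical may also collapse with the aroyl group over the bridge (wrong C-alpha), and the lack of facial bias halves the usable material. The fallback makes the C8–C-alpha bond by a known intramolecular Mukaiyama aldol addition. It sets out from 14: TBSOTf and 2,6-lutidine give the alpha-silyloxy ketone F1, and TMSOTf with Et3N in CH2Cl2 at −78 °C gives the trimethylsilyl enol ether F2. TiCl4 in CH2Cl2 at −78 °C then adds C-alpha to the activated C8 carbonyl (5-exo-trig, anti to An expected); aqueous work-up gives the tertiary alcohol. C-beta–H is already in place, so steps 12 to 14 are bypassed and the route is rejoined at 19 after separation of diastereomers.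

2. Step 14. Ionisation of the ketal may be followed by Grob-type cycloreversion of the C8–C-alpha bond back to 16 or by a 1,2-acyl shift before hydride arrives, and hydride may add to the wrong face of C-beta. The fallback delivers the hydride intramolecularly. It sets out from 17: i-Pr2Si(H)OTf (from i-Pr2SiHCl and AgOTf) with 2,6-di-tert-butyl-4-methylpyridine in CH2Cl2 at −78 °C places a hydridosilyl group on O8 as the ketal ionises. That group transfers its hydride to C-beta through a six-membered transition state on the O8 face, and aqueous NaHCO3 gives the O8 hydroxy(diisopropyl)silyl ether F3. HF·pyridine in THF at 0 °C cleaves it, and the route is rejoined at 19.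

3. Step 15. The C8 alkoxide may undergo retro-aldol cleavage of the C8–C-alpha bond, and the enolate so formed would expel O7 by beta-elimination, before the SNAr closes ring C. The fallback never forms a stoichiometric alkoxide. It sets out from 18, isolated from step 14 by omitting the methanolysis. Bu4N[Ph3SiF2] (10 mol %) in DMF at −20 °C → rt releases O8 only at catalytic concentration; each SNAr event returns the fluoride that carries the chain, and fluorotriethylsilane is lost. The route is rejoined at 20.

**Further compounds**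
F1 | step 13 | alpha-(tert-butyldimethylsilyloxy) ketone from 14 | COc1ccc(cc1)[C@H]1CCC2=C(O1)C(=O)C(OC(c3ccc(OC)cc3)C(O[Si](C)(C)C(C)(C)C)C(=O)c3c(F)cc(OC)cc3OC)=CC2=O
F2 | step 13 | trimethylsilyl enol ether of F1 | COc1ccc(cc1)[C@H]1CCC2=C(O1)C(=O)C(OC(c3ccc(OC)cc3)C(O[Si](C)(C)C(C)(C)C)=C(O[Si](C)(C)C)c3c(F)cc(OC)cc3OC)=CC2=O
F3 | step 14 | O8 hydroxy(diisopropyl)silyl ether of 19 | COc1ccc([C@H]2CCC3=C(O2)[C@]2(O[Si](O)(C(C)C)C(C)C)[C@@](O[Si](C)(C)C(C)(C)C)(C(=O)c4c(F)cc(OC)cc4OC)[C@H](c4ccc(OC)cc4)OC2=CC3=O)cc1
F0 | step 15 | none | none
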